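Time is what we count in this flask: how much of the lag of J has passed when 20% of the G are converted.

in all of them: Q 5 mol%
- north: G 0.042 M; D 2 equiv; X 0.030 M; run made earlier
- south-west: G 0.066 M; D 2 equiv; X 0.030 M; run made earlier
- south-east: G 0.030 M; D 3 equiv; X 0.030 M; run made earlier
- flask: G 0.030 M; D 2.00 equiv; X 0.0300 M

| run | time / min | J / % | G / % |
|---|---|---|---|
| north | 8.00 | 3.7 | 34.4 |
| north | 20.0 | 4.4 | 26.4 |
| north | 40.0 | 8.8 | 17.7 |
| north | 60.0 | 11.9 | 15.0 |
| south-west | 8.00 | 2.7 | 48.0 |
| south-west | 20.0 | 6.9 | 37.8 |
| south-west | 40.0 | 19.8 | 33.0 |
| south-west | 60.0 | 28.2 | 23.5 |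
| south-east | 15.0 | 0.4 | 15.1 |
| south-east | 30.0 | 1.2 | 7.8 |
| south-east | 50.0 | 3.8 | 5.0 |
| south-east | 60.0 | 4.5 | 4.2 |

(each reading ± 1 percentage point)

1. factor on the rate of making J when 20% of the G are converted if Q is charged twice over
2. factor on the rate when 20% of the G are converted if Q is charged at 1 mol% instead

- the earlier runs were read with a standard deviation of 1 percentage point

1. In the south-east run c_G and c_X start equal. Reading the loss of G as second-order capture by X, the 30.0 min reading gives 13.1 /M/min. So we expect the flask to reach 20% at 0.634 min, and we take that time as free of Q.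

2. We follow J made per minute per G present. In the south-west run this reads 0.00816 /min early and 0.0149 /min late. Taking the late value as the finished one, the early value is about half of it, so we read the lag (induction period) of that run as having a half-life near 14.0 min.

3. The late value in the north run reads 0.00948 /min. The south-west reading is 1.57 times this, and c_Q in the south-west run is 1.57 times that of the north run. But c_G and c_D rose with c_Q, so first order in Q is our assumption. We assume the same pacing for the lag, which gives the flask 30.8 min.

4. The flask then stands at 0.0206: this is the lag count, the lag half-lives elapsed at a fixed conversion.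

5. We take the rate as c_Q times the finished share of the lag. A finished lag gives the lower bound on the effect, 2 and 0.200. A share proportional to the count gives the upper bound, 4 and 0.0400. Our count tightens these to 3.97 and 0.0402.

6. The forecast, 2 and 0.2, stands at the first-order end of this bracket: "I expect roughly first order in Q".

7. Doubling Q gives 3.68, and the 1 mol% charge, with a count of 0.00412, gives 0.0430.

    G + X → L (k = 9.11 /M/min)
    D + E → Q + J (k = 33.6 /M/min)
    Q + Z ⇌ E (K = 1400 /M, k = 33.8 /M/min)
    G + Q ⇌ Q + Z (K = 0.370, k = 6.23 /M/min)

In the flask G + X → L had half its turnover up to 50.0 min done by 3.07 min, and the 20% mark passed at 0.878 min, which on our lag half-life is a count of 0.0285, beside the 0.0206 we reckoned. Q + Z → E had 22% of its turnover up to that same time behind it at 10.0 min, the rate of making J was 6.6 times its 20% value at 7.67 min, and at 50.0 min the flask held J at 4.64% of the G charged.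

The runs were computed for an exercise, and the scatter is random.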